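The data were generated by integration with constants of no real substance; the scatter is artificial.

In a one-step world reagent meets substrate and nothing else, so a reagent charge twice that of substrate would carry the substrate through to target. The east run does not behave so.

| flask | substrate | partner | reagent | remark | time |
|---|---|---|---|---|---|
| north-east | 2 mM | 1.3 mM | 4 mM | run made earlier |  |
| east | 2 mM | 19 mM | 4 mM | run made earlier |  |
| dawn | 2.0 mM | 1.50 mM | 4.00 mM |  | 2.5 min |
| autumn | 2.0 mM | 3.00 mM | 4.00 mM |  | 2.5 min |
| winter | 2.0 mM | 6.00 mM | 4.00 mM |  | 2.5 min |
| summer | 2.0 mM | 12.0 mM | 4.00 mM |  | 2.5 min |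
| spring | 2.0 mM | 25.0 mM | 4.00 mM |  | 2.5 min |

| run | time / min | target / % | substrate / % |
|---|---|---|---|
| north-east | 0.200 | 4.1 | 35.6 |
| north-east | 0.417 | 14.7 | 20.0 |
| north-east | 0.667 | 19.4 | 12.5 |
| north-east | 1.33 | 32.9 | 3.3 |
| north-east | 2.50 | 43.4 | 0.2 |
| east | 0.200 | 6.9 | 87.8 |
| east | 0.417 | 8.4 | 86.9 |
| east | 0.667 | 9.2 | 84.0 |
| east | 1.33 | 9.3 | 88.2 |
| east | 2.50 | 9.7 | 84.5 |

(scatter of a reading: 1 percentage point)

- the analysis behind the earlier runs scatters by 1 percentage point, standard deviation
- "hardly changes" means that all values lie within two and a half points (for a concentration: within two and a half percent of the largest)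

- amount of target at the end, in percent of the substrate charged for dawn, autumn, winter, summer, spring, in this order
- how that number moves from the first to the last of them (hardly changes / falls, then rises / falls all the way / rises, then falls / rises all the way)

We keep a ledger of the reagent. In east the substrate readings lie flat, with a mean of 86.3 %, so we read the substrate entry as 0.274 mM. We read the stall as the 4 mM of reagent being used up, and book the remaining 3.73 mM to partner, which leaves 80.4 % of east's partner. The north-east run permits this, since its substrate and partner together ask for 3.30 mM, less than its 4 mM of reagent.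

If reagent meets each consumer at a rate proportional to that consumer's concentration, the logarithms of the fractions left keep a fixed ratio. East reads 0.676. This is the selectivity factor, the logarithm of the fraction of substrate left over that of the fraction of partner left. East's last target reading, per substrate used, gives a target share of 70.7 %.

In winter reagent is the limiting reagent, since substrate and partner ask for 8.00 mM. We start by booking the whole charge to partner, derive the substrate entry from the factor, return that amount to partner and go round again. The substrate entry runs 1.05 mM, 0.735 mM, 0.824 mM, 0.798 mM. The books close with 3.20 mM to partner, and our winter target is 28.2 %.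

The forecast gives 48 %, 60 %, 55 %, 24 % and 6 %, shape rises, then falls, holding that “this destruction must be steeper than first order in partner”. Our winter figure is lower than its 55 %, and there the two part.

The flasks give 47.3 %, 50.6 %, 29.4 %, 15.6 % and 7.69 %, shape rises, then falls.

    substrate + reagent → open intermediate (k = 32.0 M⁻¹ s⁻¹)
    reagent + partner → second intermediate (k = 48.0 M⁻¹ s⁻¹)
    open intermediate + second intermediate → target (k = 15.0 M⁻¹ s⁻¹)
    target ⇌ isomer of the product (K = 0.350, k = 0.0380 s⁻¹)

Winter ends with 0 % of reagent, 60.1 % of substrate and 46.6 % of partner. Two rounds with the factor for spring give substrate entries of 0.222 mM and 0.210 mM, hence 89.5 % of substrate left and 7.41 % of target. Spring stands at 89.6 % of substrate and 7.69 % of target.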